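**Assumptions**
- Dihydrocurcumin has no stereocenter. The only stereo element is the E-alkene, so "single enantiomer" is moot.
- The diketo form in the SMILES is taken as the same compound as its keto-enol tautomer.

**Retrosynthetic overview**
1. The enone C=C is disconnected by a boron-mediated aldol condensation (Pabon-type). This gives vanillin and the 1,3-diketone 1-(4-hydroxy-3-methoxyphenyl)hexane-3,5-dione (3), which reacts at its terminal CH₃.
2. Diketone 3 is disconnected by a Claisen acetylation of the methyl side of zingerone (1) with ethyl acetate (2).
3. No rings are formed, because both aryl rings are already present in the commercial starting materials. No protecting groups are needed.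

---

**Step 1**
Reactants: 1 (zingerone, 4-(4-hydroxy-3-methoxyphenyl)butan-2-one); 2 (ethyl acetate)
Product: 3, 1-(4-hydroxy-3-methoxyphenyl)hexane-3,5-dione
Conditions: NaH (3 equiv), EtOAc (excess), THF, reflux; then 1 M HCl work-up
Reagents that add atoms: ethyl acetate, CCOC(C)=O (supplies the acetyl group). NaH and HCl leave no atoms in the product.
Why: Excess NaH deprotonates the phenol and then the ketone at its less hindered CH₃. The enolate attacks EtOAc in a crossed Claisen condensation. The resulting β-diketone is deprotonated to a stabilised enolate, which drives the reaction, and acidic work-up regenerates the phenol and the diketone. There is no new stereocenter.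

**Step 2**
Reactants: 3 (1-(4-hydroxy-3-methoxyphenyl)hexane-3,5-dione); 4 (vanillin, 4-hydroxy-3-methoxybenzaldehyde)
Product: 5, dihydrocurcumin, (E)-1,7-bis(4-hydroxy-3-methoxyphenyl)hept-1-ene-3,5-dione
Conditions: B₂O₃, B(OBu)₃, EtOAc, 70–80 °C, then n-BuNH₂ (cat.), 80 °C; then 0.4 M HCl, 60 °C
Reagents that add atoms: none. Vanillin is a reactant. The boron reagents and butylamine are removed in the hydrolytic work-up, and the acid adds no atoms to the product.
Why: B₂O₃ and B(OBu)₃ chelate the 1,3-diketone as a boron enolate complex. This blocks Knoevenagel reaction at C4, the CH₂ between the two carbonyls, and leaves the terminal CH₃ as the nucleophile. The amine-catalysed aldol condensation (Pabon-type) with vanillin occurs at that CH₃, and dehydration gives the thermodynamically favoured E-enone. The free phenols survive. Acid hydrolysis releases the diketone. The CH₂CH₂Ar side is untouched, so the saturated chain is retained.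

---

**Self-check**
- Target SMILES COc1cc(/C=C/C(=O)CC(=O)CCc2ccc(O)c(OC)c2)ccc1O has an Ar–CH=CH–CO–CH₂–CO–CH₂CH₂–Ar skeleton. Each aryl is 4-OH-3-OMe, the alkene is E, and there are no stereocenters. Compound 5 matches all of this.
- Atom count for step 1: C₁₁H₁₄O₃ + C₂H₂O (acetyl, net of EtOH) = C₁₃H₁₆O₄ (3).
- Atom count for step 2: C₁₃H₁₆O₄ + C₈H₈O₃ − H₂O = C₂₁H₂₂O₆, which is dihydrocurcumin.
- The Step 1 conditions are compatible with the phenol and the ketone. The Step 2 conditions are compatible with the free phenols, the diketone and the preformed saturated chain. Neither step touches an alkene that has to be preserved, because the only alkene is created in the last step.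
- The E geometry is set in the dehydration and is not changed afterwards.

---

**Compound list**

| No. | Name | SMILES | Role |
|---|---|---|---|
| 1 | Zingerone | COc1cc(CCC(C)=O)ccc1O | starting material |
| 2 | Ethyl acetate | CCOC(C)=O | starting material |
| 3 | 1-(4-Hydroxy-3-methoxyphenyl)hexane-3,5-dione | COc1cc(CCC(=O)CC(C)=O)ccc1O | intermediate |
| 4 | Vanillin | COc1cc(C=O)ccc1O | starting material |
| 5 | Dihydrocurcumin | COc1cc(/C=C/C(=O)CC(=O)CCc2ccc(O)c(OC)c2)ccc1O | target |

**Total steps:** 2. **Longest linear sequence:** 2 steps (1 → 3 → 5).

**Three steps most likely to fail**
1. **Step 1, regioselectivity and yield.** Acetylation may occur at the internal CH₂ instead of the CH₃, and EtOAc may self-condense.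
   - Fallback: change to a dianion alkylation. Treat acetylacetone with NaH then n-BuLi to form the dianion, and alkylate its terminal carbon with 4-(TBSO)-3-methoxybenzyl bromide. Removing the TBS group (HF·pyridine) then gives 3.
2. **Step 2, condensation selectivity.** Side products include aldol at the internal CH₂ and vanillin oligomers, and they are hard to separate.
   - Fallback: use a Claisen-based assembly. Treat bis-TBS-protected dehydrozingerone with LiHMDS and methyl 3-(4-TBSO-3-methoxyphenyl)propanoate to build the diketone with the enone already in place. Remove the TBS groups with buffered HF·pyridine.
3. **Step 2, boron-complex hydrolysis and product stability.** The β-diketone-enone can undergo retro-Claisen or retro-aldol cleavage, oxidise, or photoisomerise to Z under the hot acidic conditions.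
   - Fallback: avoid hot aqueous acid by releasing the boron complex under mild conditions, with a short room-temperature treatment using aqueous oxalic acid or a buffered work-up. If that fails, switch to the protected Claisen route in item 2, which never forms a boron complex.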